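**Plan**
Retrosynthesis: the C4=C15 methylene is traced back to a C4 ketone, and the triene chain is cut at C13=C14 and C11=C12 back to a C7 acetyl group, itself from isopropenyl. Ring A is then cut at C2–C3 and C1–Br, leaving ring B with a bromoacetyl group on C5 and a vinyl group on C10.
Enabling feature: in ring A, C1 carries Br beside quaternary C10, and C4 is at carbonyl level beside the C5 carbinol. C1–C2 can therefore be read as a former vinyl group and C3 as a former α-keto radical, joined by a 6-endo bromine atom-transfer radical cyclisation.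
Forward: ring B is the carvone ring. C10 is made quaternary by Michael addition to methyl acrylate and the propanoate arm is cut down to vinyl. C5 receives acetyl (enol triflate, Stille) and then oxygen (1,4-hydrosilylation, Rubottom). Bromination and closure of ring A follow, then ozonolysis, two olefinations, C4 methylenation and desilylation.
Stereochemistry: C7 comes from (R)-carvone, C10 from the (R)-1-phenylethylamine imine, C5 from epoxidation anti to the axial C10 methyl, and C1 from bromine transfer to the face opposite the axial 5α-OSiEt3. Both chain alkenes are E, from an acid-equilibrated enal and an E-selective phosphonate olefination.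

Key step: step 10

Remark: bicyclic compounds carry eudesmane numbering (ring A = C1–C5, C10; ring B = C5–C10; C14 = methyl on C10; C15 on C4; C11 on C7) and β is the face of the C10 methyl; phosphonates 21 and 24 are taken as purchased reagents.

Step 1
Reactants: 1 (R)-(−)-carvone
Product: 2 (2R,5R)-2-methyl-5-(prop-1-en-2-yl)cyclohexan-1-one (trans-dihydrocarvone, formed together with its C2 epimer)
Conditions: L-Selectride (1.1 equiv), THF, −78 °C; then H2O, → rt
Reagents that add atoms: none
Why: Conjugate hydride reduction of the enone by the hindered trialkylborohydride leaves the isopropenyl group and the chiral-pool centre (later C7) untouched; the configuration at C2 is irrelevant because that carbon becomes trigonal in step 2.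

Step 2
Reactants: 2 trans-dihydrocarvone (C2-epimer mixture); 3 (R)-1-phenylethylamine; 4 methyl acrylate
Product: 7 methyl 3-[(1S,4R)-1-methyl-2-oxo-4-(prop-1-en-2-yl)cyclohexyl]propanoate, via ketimine 5 (not isolated), via adduct imine 6 (not isolated)
Conditions: 3 (1.05 equiv), TsOH (cat.), toluene, reflux (−H2O); then 4 (2 equiv), THF, 50 °C; then 20% aq. AcOH, rt
Reagents that add atoms: methyl acrylate, C=CC(=O)OC; water, O
Why: Auxiliary-controlled Michael addition of a chiral imine: the more substituted secondary-enamine tautomer adds to the acrylate through a compact chair-like aza-ene transition state on the face away from the phenyl group, so the (R)-amine should set the quaternary centre (later C10) with methyl cis to isopropenyl, overriding the weaker bias of the ring; hydrolysis returns the ketone and the amine.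

Step 3
Reactants: 7 keto ester
Product: 8 3-[(1S,4R)-1-methyl-2-oxo-4-(prop-1-en-2-yl)cyclohexyl]propanoic acid
Conditions: LiOH·H2O, THF/MeOH/H2O, rt; then 1 M HCl
Reagents that add atoms: lithium hydroxide, [Li+].[OH-]
Why: Ester saponification; the α-carbon of the ketone on the chain side is quaternary and cannot epimerise.

Step 4
Reactants: 8 keto acid
Product: 9 (2S,5R)-2-ethenyl-2-methyl-5-(prop-1-en-2-yl)cyclohexan-1-one
Conditions: Pb(OAc)4 (1.5 equiv), Cu(OAc)2·H2O (0.3 equiv), pyridine, benzene, 80 °C
Reagents that add atoms: none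
Why: Kochi oxidative decarboxylation: the lead(IV) carboxylate loses CO2 to a primary alkyl radical that Cu(II) oxidises with loss of a β-hydrogen, which turns the propanoic acid arm into a vinyl group on the quaternary carbon without touching a stereocentre.

Step 5
Reactants: 9 vinyl ketone
Product: 10 (3R,6S)-6-ethenyl-6-methyl-3-(prop-1-en-2-yl)cyclohex-1-en-1-yl trifluoromethanesulfonate
Conditions: KHMDS (1.2 equiv), THF, −78 °C; PhNTf2 (1.2 equiv), −78 → 0 °C
Reagents that add atoms: N-phenylbis(trifluoromethanesulfonimide), O=S(=O)(N(c1ccccc1)S(=O)(=O)C(F)(F)F)C(F)(F)F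
Why: Only C6 bears α-hydrogens, so enolate formation is regiospecific and O-triflation gives the enol triflate.

Step 6
Reactants: 10 enol triflate; 11 tributyl(1-ethoxyvinyl)stannane
Product: 13 1-[(3R,6S)-6-ethenyl-6-methyl-3-(prop-1-en-2-yl)cyclohex-1-en-1-yl]ethan-1-one, via ethoxydiene 12 (not isolated)
Conditions: 11 (1.3 equiv), Pd(PPh3)4 (5 mol%), LiCl (3 equiv), THF, 65 °C; then 1 M HCl, rt
Reagents that add atoms: tributyl(1-ethoxyvinyl)stannane, CCCC[Sn](CCCC)(CCCC)C(=C)OCC; water, O
Why: Stille coupling of the enol triflate with an acetyl-anion equivalent, a reaction that works on triflates flanked by a quaternary carbon (steroidal 17-enol triflates), followed by mild hydrolysis of the enol ether to the methyl enone (C3–C4 of ring A).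

Step 7
Reactants: 13 enone
Product: 14 triethyl({1-[(2S,5R)-2-ethenyl-2-methyl-5-(prop-1-en-2-yl)cyclohexylidene]ethoxy})silane (C4=C5 geometry immaterial)
Conditions: Et3SiH (1.5 equiv), RhCl(PPh3)3 (2 mol%), THF, 50 °C
Reagents that add atoms: triethylsilane, CC[SiH](CC)CC
Why: Rhodium-catalysed 1,4-hydrosilylation of an enone with a monohydrosilane gives the tetrasubstituted C4=C5 silyl enol ether regiospecifically, while the isopropenyl group and the neopentyl vinyl group should react far more slowly.

Step 8
Reactants: 14 silyl enol ether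
Product: 16 1-[(1S,2S,5R)-2-ethenyl-2-methyl-5-(prop-1-en-2-yl)-1-(triethylsilyloxy)cyclohexyl]ethan-1-one, via silyloxy epoxide 15 (not isolated)
Conditions: mCPBA (1.05 equiv), CH2Cl2, −20 → 0 °C
Reagents that add atoms: 3-chloroperoxybenzoic acid, OOC(=O)c1cccc(Cl)c1
Why: Rubottom oxidation: the electron-rich tetrasubstituted enol ether is epoxidised well before the other alkenes, and in the ring-B chair with equatorial isopropenyl the axial C10 methyl covers the β face of C5, so oxygen should enter from the α face (as in the 17α-hydroxylation of steroidal Δ17(20)-enol derivatives) before epoxide opening with 1,4-silyl shift gives the 5α-silyl ether.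

Step 9
Reactants: 16 silyloxy methyl ketone
Product: 18 2-bromo-1-[(1S,2S,5R)-2-ethenyl-2-methyl-5-(prop-1-en-2-yl)-1-(triethylsilyloxy)cyclohexyl]ethan-1-one, via trimethylsilyl enol ether 17 (not isolated)
Conditions: LiHMDS (1.3 equiv), TMSCl (1.5 equiv), THF, −78 °C; then NBS (1.1 equiv), −78 → 0 °C
Reagents that add atoms: N-bromosuccinimide, O=C1CCC(=O)N1Br
Why: The methyl group is the only enolisable position (C5 is fully substituted), and electrophilic bromination of the terminal silyl enol ether by NBS is much faster than attack on the two isolated alkenes.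

Step 10
Reactants: 18 bromoacetyl vinyl cyclohexane
Product: 19 1β-bromo-5α-(triethylsilyloxy)-15-noreudesm-11-en-4-one (trans-decalin, 10β-methyl, 7β-isopropenyl)
Conditions: CuBr (10 mol%), tris(2-pyridylmethyl)amine (10 mol%), AIBN (10 mol%), degassed ClCH2CH2Cl (0.01 M), 80 °C
Reagents that add atoms: none
Why: Cu(I)–amine abstracts bromine from 18 to give the C3 α-keto radical and Cu(II)–Br; the radical adds to the terminal vinyl carbon C2 (new C2–C3 bond), and the secondary C1 radical takes bromine back from Cu(II)–Br or from 18, regenerating Cu(I). The closest known reaction type is the Kharasch-type halogen atom-transfer radical cyclisation of α-halo carbonyl compounds, in which 2-oxohex-5-enyl radicals close 6-endo. Ring A closes 6-endo-trig through a chair with the C5 acyl and C10 vinyl groups both equatorial on ring B, which gives the trans-decalin; the 5-exo mode would require attack at the neopentyl internal carbon C1 and a cyclopentanone-like transition state. The new stereocentre C1 is set in the bromine transfer: the α face of the C1 radical is 1,3-syn-axial to the bulky 5α-OSiEt3 group (and to H3α and H9α), so bromine should arrive on the β face and end equatorial, which is also the more stable epimer. The radical must also cyclise before it adds to the isopropenyl group of a second molecule; high dilution, the two fully substituted tether carbons and reversible capping of the uncyclised radical by Cu(II)–Br should secure this.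

Step 11
Reactants: 19 bromo ketone
Product: 20 1β-bromo-5α-(triethylsilyloxy)-13,15-dinoreudesmane-4,11-dione (7β-acetyl)
Conditions: O3, CH2Cl2, −78 °C; then PPh3, → rt
Reagents that add atoms: ozone, [O-][O+]=O
Why: Ozonolysis with reductive work-up cleaves the only alkene left, and the equatorial C7 acetyl group is the stable epimer.

Step 12
Reactants: 20 diketone; 21 diethyl [(E)-2-(cyclohexylamino)vinyl]phosphonate
Product: 23 (2E)-3-[1β-bromo-4-oxo-5α-(triethylsilyloxy)-10β-methyl-trans-decalin-7β-yl]but-2-enal (eudesmane numbering; CHO trans to the ring), via N-cyclohexyl azadiene 22 (not isolated)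
Conditions: 21 (1.5 equiv), NaH (1.5 equiv), THF, 0 °C → rt; then aq. oxalic acid, toluene, rt
Reagents that add atoms: diethyl [2-(cyclohexylamino)vinyl]phosphonate, CCOP(=O)(OCC)/C=C/NC1CCCCC1; water, O
Why: Horner–Wadsworth–Emmons formyl-olefination: the phosphonate anion should attack only the unhindered methyl ketone, because the C4 ketone is screened on the β face by the syn-axial C10 methyl and on the α face by the axial silyl ether, and acid hydrolysis of the unsaturated imine should equilibrate the enal to the E isomer with CHO cis to the methyl group.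

Step 13
Reactants: 23 enal; 24 diethyl (2-methylallyl)phosphonate
Product: 25 1β-bromo-7β-[(2E,4E)-6-methylhepta-2,4,6-trien-2-yl]-5α-(triethylsilyloxy)-10β-methyl-trans-decalin-4-one (eudesmane numbering)
Conditions: 24 (1.5 equiv), n-BuLi (1.4 equiv), THF, −78 °C; then 23, DMPU, −78 °C → rt
Reagents that add atoms: diethyl (2-methylallyl)phosphonate, CCOP(=O)(OCC)CC(C)=C
Why: Horner–Wadsworth–Emmons olefination of an aldehyde with an allylic phosphonate anion, which reacts at its α-carbon and should give the E-disubstituted alkene, the aldehyde being consumed at −78 °C while the hindered C4 ketone stays untouched.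

Step 14
Reactants: 25 triene ketone
Product: 26 1β-bromo-4-methylidene-7β-[(2E,4E)-6-methylhepta-2,4,6-trien-2-yl]-5α-(triethylsilyloxy)-10β-methyl-trans-decalin (eudesmane numbering)
Conditions: Tebbe reagent (2.5 equiv), pyridine, THF–toluene, −40 °C → rt; aq. NaOH quench
Reagents that add atoms: Tebbe reagent, c1cc[cH-]c1.c1cc[cH-]c1.[Ti+2]1C[Al-](C)(C)[Cl+]1
Why: Tebbe methylenation: the small, non-basic titanocene methylidene converts hindered and enolisable ketones into methylene compounds through an oxatitanacyclobutane, avoiding enolisation toward C3 that could displace the C1 bromide.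

Step 15
Reactants: 26 silyl ether
Product: 27 target, (1R,5R,7R,10R)-1-bromo-4-methylidene-7-[(2E,4E)-6-methylhepta-2,4,6-trien-2-yl]-10-methyl-trans-decalin-5-ol (eudesmane numbering; 1β-Br, 5α-OH)
Conditions: HF·pyridine, pyridine, THF, 0 °C → rt
Reagents that add atoms: none
Why: Buffered fluoride cleavage of the silyl ether under non-basic conditions, so that no C5 alkoxide forms; such an alkoxide would be aligned for Grob fragmentation of the C5–C10 bond with loss of the antiperiplanar equatorial C1 bromide.

**Compound list**
1 | (R)-(−)-carvone | CC1=CC[C@@H](C(C)=C)CC1=O | starting material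
2 | (2R,5R)-2-methyl-5-(prop-1-en-2-yl)cyclohexan-1-one (with its C2 epimer) | C[C@@H]1CC[C@@H](C(C)=C)CC1=O | intermediate
3 | (R)-1-phenylethylamine | C[C@@H](N)c1ccccc1 | starting material
4 | methyl acrylate | C=CC(=O)OC | starting material
5 | N-[(1R)-1-phenylethyl] ketimine of 2 (C2 epimers equilibrating) | CC1CC[C@@H](C(C)=C)CC1=N[C@H](C)c1ccccc1 | intermediate
6 | N-[(1R)-1-phenylethyl] imine of keto ester 7 | COC(=O)CC[C@]1(C)CC[C@@H](C(C)=C)CC1=N[C@H](C)c1ccccc1 | intermediate
7 | methyl 3-[(1S,4R)-1-methyl-2-oxo-4-(prop-1-en-2-yl)cyclohexyl]propanoate | CC(=C)[C@@H]1CC[C@@](C)(CCC(=O)OC)C(=O)C1 | intermediate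
8 | 3-[(1S,4R)-1-methyl-2-oxo-4-(prop-1-en-2-yl)cyclohexyl]propanoic acid | CC(=C)[C@@H]1CC[C@@](C)(CCC(=O)O)C(=O)C1 | intermediate
9 | (2S,5R)-2-ethenyl-2-methyl-5-(prop-1-en-2-yl)cyclohexan-1-one | CC(=C)[C@@H]1CC[C@@](C)(C=C)C(=O)C1 | intermediate
10 | (3R,6S)-6-ethenyl-6-methyl-3-(prop-1-en-2-yl)cyclohex-1-en-1-yl trifluoromethanesulfonate | CC(=C)[C@@H]1CC[C@@](C)(C=C)C(OS(=O)(=O)C(F)(F)F)=C1 | intermediate
11 | tributyl(1-ethoxyvinyl)stannane | CCCC[Sn](CCCC)(CCCC)C(=C)OCC | starting material
12 | (3R,6S)-1-(1-ethoxyethenyl)-6-ethenyl-6-methyl-3-(prop-1-en-2-yl)cyclohex-1-ene | CC(=C)[C@@H]1CC[C@@](C)(C=C)C(C(=C)OCC)=C1 | intermediate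
13 | 1-[(3R,6S)-6-ethenyl-6-methyl-3-(prop-1-en-2-yl)cyclohex-1-en-1-yl]ethan-1-one | CC(=C)[C@@H]1CC[C@@](C)(C=C)C(C(C)=O)=C1 | intermediate
14 | triethyl({1-[(2S,5R)-2-ethenyl-2-methyl-5-(prop-1-en-2-yl)cyclohexylidene]ethoxy})silane | CC(=C)[C@@H]1CC[C@@](C)(C=C)C(=C(C)O[Si](CC)(CC)CC)C1 | intermediate
15 | spiro silyloxy-oxirane of 14 (oxygen on the α face of C5) | CC(=C)[C@@H]1CC[C@@](C)(C=C)[C@@]2(OC2(C)O[Si](CC)(CC)CC)C1 | intermediate
16 | 1-[(1S,2S,5R)-2-ethenyl-2-methyl-5-(prop-1-en-2-yl)-1-(triethylsilyloxy)cyclohexyl]ethan-1-one | CC(=C)[C@@H]1CC[C@@](C)(C=C)[C@](O[Si](CC)(CC)CC)(C(C)=O)C1 | intermediate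
17 | trimethylsilyl enol ether of 16 (terminal C3=C4) | CC(=C)[C@@H]1CC[C@@](C)(C=C)[C@](O[Si](CC)(CC)CC)(C(=C)O[Si](C)(C)C)C1 | intermediate
18 | 2-bromo-1-[(1S,2S,5R)-2-ethenyl-2-methyl-5-(prop-1-en-2-yl)-1-(triethylsilyloxy)cyclohexyl]ethan-1-one | CC(=C)[C@@H]1CC[C@@](C)(C=C)[C@](O[Si](CC)(CC)CC)(C(=O)CBr)C1 | intermediate
19 | 1β-bromo-5α-(triethylsilyloxy)-15-noreudesm-11-en-4-one | CC(=C)[C@@H]1CC[C@@]2(C)[C@H](Br)CCC(=O)[C@]2(O[Si](CC)(CC)CC)C1 | intermediate
20 | 1β-bromo-5α-(triethylsilyloxy)-13,15-dinoreudesmane-4,11-dione | CC(=O)[C@@H]1CC[C@@]2(C)[C@H](Br)CCC(=O)[C@]2(O[Si](CC)(CC)CC)C1 | intermediate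
21 | diethyl [(E)-2-(cyclohexylamino)vinyl]phosphonate | CCOP(=O)(OCC)/C=C/NC1CCCCC1 | starting material
22 | N-cyclohexyl imine of enal 23 | C1CCCCC1N=C/C=C(\C)[C@@H]1CC[C@@]2(C)[C@H](Br)CCC(=O)[C@]2(O[Si](CC)(CC)CC)C1 | intermediate
23 | (2E)-3-[1β-bromo-4-oxo-5α-(triethylsilyloxy)-10β-methyl-trans-decalin-7β-yl]but-2-enal | O=C/C=C(\C)[C@@H]1CC[C@@]2(C)[C@H](Br)CCC(=O)[C@]2(O[Si](CC)(CC)CC)C1 | intermediate
24 | diethyl (2-methylallyl)phosphonate | CCOP(=O)(OCC)CC(C)=C | starting material
25 | 1β-bromo-7β-[(2E,4E)-6-methylhepta-2,4,6-trien-2-yl]-5α-(triethylsilyloxy)-10β-methyl-trans-decalin-4-one | C=C(C)/C=C/C=C(\C)[C@@H]1CC[C@@]2(C)[C@H](Br)CCC(=O)[C@]2(O[Si](CC)(CC)CC)C1 | intermediate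
26 | 1β-bromo-4-methylidene-7β-[(2E,4E)-6-methylhepta-2,4,6-trien-2-yl]-5α-(triethylsilyloxy)-10β-methyl-trans-decalin | C=C(C)/C=C/C=C(\C)[C@@H]1CC[C@@]2(C)[C@H](Br)CCC(=C)[C@]2(O[Si](CC)(CC)CC)C1 | intermediate
27 | (1R,5R,7R,10R)-1-bromo-4-methylidene-7-[(2E,4E)-6-methylhepta-2,4,6-trien-2-yl]-10-methyl-trans-decalin-5-ol (CNP0385268.1) | C=C(C)/C=C/C=C(\C)[C@@H]1CC[C@@]2(C)[C@H](Br)CCC(=C)[C@]2(O)C1 | target

**Count**
Total steps: 15. Longest linear sequence: 15 steps (1 → 27; all other inputs are purchased).

**Steps most likely to fail**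

Step 10. The bromine transfer to the C1 radical may be too slow or insufficiently face-selective, and the α-keto radical may add to an isopropenyl group of another molecule before it cyclises, leading to oligomers. The fallback separates ring closure from bromination and sets out from 18. Displacement of bromide with potassium O-ethyl xanthate in acetone gives the α-xanthyl ketone F1. Dilauroyl peroxide, added in portions in refluxing 1,2-dichloroethane, then drives the same 6-endo closure as a degenerative xanthate-transfer chain, which tolerates slow cyclisations, to give the ring-closed C1 xanthate F2. Radical exchange of the xanthate for bromine with ethyl 2-bromo-2-methylpropanoate and dilauroyl peroxide in hot chlorobenzene returns to the route at 19.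

Step 14. Addition to the C4 carbonyl may fail because both faces are hindered, or the titanium carbene may be consumed by the triene. The fallback sets out from 25. The small, weakly basic reagent from (trimethylsilyl)methyllithium and CeCl3 adds to the ketone in THF at −78 °C to give the β-hydroxysilane F3. Acid-promoted anti Peterson elimination (AcOH buffered with NaOAc, 40 °C) returns to the route at 26. The base-promoted variant is avoided because a C4 alkoxide could take the silyl group from O5 and release the fragmentation-prone C5 alkoxide.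

Step 12. The basic phosphonate anion may enolise the C4 ketone toward C3, after which bromide can be lost by internal 1,3-displacement. Olefination of the α-branched methyl ketone may also be slow or give incomplete E control. The fallback sets out from 20. CeCl3-promoted addition of ethynylmagnesium bromide to the methyl ketone (the C4 ketone being too hindered) gives the tertiary propargylic alcohol F4. Meyer–Schuster rearrangement under neutral catalysis (MoO2(acac)2 with Ph3PAuCl/AgOTf, toluene, rt) then returns to the route at the E-enal 23.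

**Further compounds**
F1 | step 10 | O-ethyl S-{2-oxo-2-[(1S,2S,5R)-2-ethenyl-2-methyl-5-(prop-1-en-2-yl)-1-(triethylsilyloxy)cyclohexyl]ethyl} carbonodithioate | CC(=C)[C@@H]1CC[C@@](C)(C=C)[C@](O[Si](CC)(CC)CC)(C(=O)CSC(=S)OCC)C1
F2 | step 10 | 1-[(ethoxycarbonothioyl)sulfanyl]-5α-(triethylsilyloxy)-15-noreudesm-11-en-4-one (either C1 epimer) | CC(=C)[C@@H]1CC[C@@]2(C)C(SC(=S)OCC)CCC(=O)[C@]2(O[Si](CC)(CC)CC)C1
F3 | step 14 | 4-hydroxy-4-[(trimethylsilyl)methyl] adduct of 25 (either C4 epimer) | C=C(C)/C=C/C=C(\C)[C@@H]1CC[C@@]2(C)[C@H](Br)CCC(O)(C[Si](C)(C)C)[C@]2(O[Si](CC)(CC)CC)C1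
F4 | step 12 | 11-ethynyl-11-hydroxy adduct of 20 (either C11 epimer) | C#CC(C)(O)[C@@H]1CC[C@@]2(C)[C@H](Br)CCC(=O)[C@]2(O[Si](CC)(CC)CC)C1
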